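Ring A is a hexasubstituted benzene whose oxygens at C5/C8a and C6/C8 are pairwise equivalent about the C7···C4a axis once O1 is written as a methoxy group. The route therefore disconnects both bonds of the C4 carbonyl (C4a–C4 and C4–C3): a mirror-symmetric 1-iodo-4-isopropoxy-2,3,5,6-tetramethoxybenzene, carbon monoxide and 4-ethynylanisole are joined in one palladium-catalysed carbonylative alkynylation. This three-component step installs the whole C3 bridge and ring B at the most hindered ring carbon, with C7–O already unique. The pyranone then closes on either homotopic ortho-methoxy group by chelation-controlled demethylation and 6-endo cyclisation.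

Key step: step 4

Remark: the target has no stereocentre or other stereogenic element (it is achiral), so "single enantiomer" requires no stereocontrol and all SMILES carry no stereodescriptors.

Step 1
Reactants: 1 1,2,4,5-tetramethoxybenzene
Product: 4 2,3,5,6-tetramethoxyphenol, via aryllithium 2 (not isolated), via lithium aryltrimethoxyborate 3 (not isolated)
Conditions: n-BuLi (1.1 equiv), THF, 0 °C→rt; B(OMe)3, −78 °C→rt; 30% aq. H2O2, 0 °C→rt
Reagents that add atoms: hydrogen peroxide, OO; n-butyllithium, [Li]CCCC (lithium of 2 and 3 only); trimethyl borate, COB(OC)OC (boron unit of 3 only)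
Why: Directed ortho-metalation at a C–H flanked by two methoxy groups, borylation and peroxide-induced 1,2-aryl shift from boron to oxygen (boronate oxidation) should place the hydroxyl at the carbon that becomes C7.

Step 2
Reactants: 4 2,3,5,6-tetramethoxyphenol
Product: 5 3-isopropoxy-1,2,4,5-tetramethoxybenzene
Conditions: 2-bromopropane, K2CO3, DMF, 60 °C, N2
Reagents that add atoms: 2-bromopropane, CC(C)Br
Why: Williamson etherification of the phenoxide should give a secondary alkyl aryl ether that tolerates n-BuLi and Pd/CO/amine and is later cleaved by BCl3 in the same operation as the ortho-methyl ether.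

Step 3
Reactants: 5 3-isopropoxy-1,2,4,5-tetramethoxybenzene
Product: 7 1-iodo-4-isopropoxy-2,3,5,6-tetramethoxybenzene, via aryllithium 6 (not isolated)
Conditions: n-BuLi (1.2 equiv), THF, 0 °C→rt; I2, −78 °C→rt
Reagents that add atoms: iodine, II; n-butyllithium, [Li]CCCC (lithium of 6 only)
Why: Directed ortho-metalation of the only remaining aryl C–H (between two methoxy groups, para to the isopropoxy group) followed by iodinolysis of the aryllithium should give the symmetric iodide without any regiochemical ambiguity.

Step 4
Reactants: 7 1-iodo-4-isopropoxy-2,3,5,6-tetramethoxybenzene; 8 4-ethynylanisole (1-ethynyl-4-methoxybenzene)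
Product: 9 1-(4-isopropoxy-2,3,5,6-tetramethoxyphenyl)-3-(4-methoxyphenyl)prop-2-yn-1-one
Conditions: CO (10 bar), PdCl2(PPh3)2 (5 mol %), Et3N (3 equiv), THF, 60 °C
Reagents that add atoms: carbon monoxide, [C-]#[O+]
Why: This is a carbonylative Sonogashira three-component coupling: Pd(0) inserts into the single C–I bond of 7, CO undergoes migratory insertion to an aroyl–Pd(II) species, the amine-deprotonated alkyne 8 replaces iodide, and reductive elimination should release ynone 9, so that C4a–C4 and C4–C3 are formed in one operation. The step closes no ring and creates no stereocentre; the pyranone is closed in step 5 by a 6-endo oxa-Michael addition–elimination. The selectivity needed is acyl coupling over CO-free alkynylation and over alkyne homocoupling. The electron-rich, doubly ortho-methoxylated aryl–Pd bond should insert CO rapidly (relief of ortho strain), whereas direct coupling at this hindered aryl is slow; CO pressure and copper-free conditions reinforce this. No regiochemical question arises because 7 is mirror-symmetric with one halogen, and the aryl methyl ethers, the isopropyl ether and the anisole ring are inert to Pd(0)/CO/Et3N. The iodide is chosen over a bromide so that oxidative addition to this very electron-rich ring stays feasible at 60 °C.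

Step 5
Reactants: 9 1-(4-isopropoxy-2,3,5,6-tetramethoxyphenyl)-3-(4-methoxyphenyl)prop-2-yn-1-one
Product: 11 7-hydroxy-5,6,8-trimethoxy-2-(4-methoxyphenyl)-4H-chromen-4-one, via dihydroxy ynone 10 (not isolated)
Conditions: BCl3 (3 equiv), CH2Cl2, −78→0 °C; aq. work-up; then Et2NH, EtOH, 50 °C
Reagents that add atoms: none
Why: BCl3 should cleave the secondary isopropyl ether and, through a six-membered boron chelate to the ketone, one of the two homotopic ortho-methoxy groups (chelation-controlled Lewis-acid ether cleavage), after which diethylamine adds to the ynone and the freed ortho-phenol displaces it in a 6-endo addition–elimination (amine-mediated cyclisation of o-hydroxyaryl ynones) that leads to the flavone and not the 5-exo aurone.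

Compound list
1 | 1,2,4,5-tetramethoxybenzene | COc1cc(OC)c(OC)cc1OC | starting material
2 | (2,3,5,6-tetramethoxyphenyl)lithium | [Li]c1c(OC)c(OC)cc(OC)c1OC | intermediate
3 | lithium trimethoxy(2,3,5,6-tetramethoxyphenyl)borate | [Li+].CO[B-](OC)(OC)c1c(OC)c(OC)cc(OC)c1OC | intermediate
4 | 2,3,5,6-tetramethoxyphenol | Oc1c(OC)c(OC)cc(OC)c1OC | intermediate
5 | 3-isopropoxy-1,2,4,5-tetramethoxybenzene | CC(C)Oc1c(OC)c(OC)cc(OC)c1OC | intermediate
6 | (4-isopropoxy-2,3,5,6-tetramethoxyphenyl)lithium | [Li]c1c(OC)c(OC)c(OC(C)C)c(OC)c1OC | intermediate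
7 | 1-iodo-4-isopropoxy-2,3,5,6-tetramethoxybenzene | CC(C)Oc1c(OC)c(OC)c(I)c(OC)c1OC | intermediate
8 | 4-ethynylanisole (1-ethynyl-4-methoxybenzene) | C#Cc1ccc(OC)cc1 | starting material
9 | 1-(4-isopropoxy-2,3,5,6-tetramethoxyphenyl)-3-(4-methoxyphenyl)prop-2-yn-1-one | CC(C)Oc1c(OC)c(OC)c(C(=O)C#Cc2ccc(OC)cc2)c(OC)c1OC | intermediate
10 | 1-(2,4-dihydroxy-3,5,6-trimethoxyphenyl)-3-(4-methoxyphenyl)prop-2-yn-1-one | COc1ccc(C#CC(=O)c2c(O)c(OC)c(O)c(OC)c2OC)cc1 | intermediate
11 | 7-hydroxy-5,6,8-trimethoxy-2-(4-methoxyphenyl)-4H-chromen-4-one (7-hydroxy-4',5,6,8-tetramethoxyflavone) | COc1ccc(-c2cc(=O)c3c(OC)c(OC)c(O)c(OC)c3o2)cc1 | target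

Total step count: 5. Longest linear sequence: 5 steps (1 → 4 → 5 → 7 → 9 → 11).

Steps most likely to fail

Step 4. Oxidative addition into the electron-rich, doubly ortho-substituted C–I bond may be slow, or CO-free alkynylation may compete with CO insertion. The fallback replaces the carbonylation by polar C–C bond formation. It sets out from 5: aryllithium 6 (n-BuLi, THF) is quenched with DMF to give 4-isopropoxy-2,3,5,6-tetramethoxybenzaldehyde F1. Lithium (4-methoxyphenyl)acetylide F2 (from 8 and n-BuLi, THF, −78 °C) is added to the aldehyde to give racemic 1-(4-isopropoxy-2,3,5,6-tetramethoxyphenyl)-3-(4-methoxyphenyl)prop-2-yn-1-ol F3. Oxidation of this doubly activated carbinol with MnO2 (CH2Cl2, rt) should give ynone 9, where the route is rejoined.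

Step 5. The Lewis-acid ether cleavage may lose chemoselectivity (cleavage of a second methyl ether, in particular the other ortho/peri methoxy group), or chloride may add to the activated ynone. The fallback closes the ring by electrophile-induced demethylative cyclisation instead. It sets out from 9: ICl (CH2Cl2, −78 °C) should trigger 6-endo-dig attack of an ortho-methoxy oxygen on the iodonium-activated alkyne with loss of the methyl group, giving 3-iodo-7-isopropoxy-5,6,8-trimethoxy-2-(4-methoxyphenyl)-4H-chromen-4-one F4. Palladium-catalysed formate reduction (Pd(OAc)2, PPh3, HCO2Na, DMF, 80 °C) should remove the iodine to give 7-isopropoxy-5,6,8-trimethoxy-2-(4-methoxyphenyl)-4H-chromen-4-one F5. BCl3 (1.1 equiv, CH2Cl2, −78 °C), which cleaves a secondary alkyl aryl ether faster than the chelated 5-methoxy group, should then return to target 11.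

Step 1. The very electron-rich phenol may be over-oxidised towards a quinone under the peroxide conditions, or double lithiation may occur. The fallback introduces the oxygen by formylation and oxygen insertion, so that the phenol is set free only under non-oxidising conditions. It sets out from 1: aryllithium 2 is quenched with DMF to give 2,3,5,6-tetramethoxybenzaldehyde F6. Baeyer–Villiger oxidation (mCPBA, NaHCO3, CH2Cl2) with migration of the electron-rich aryl group should give 2,3,5,6-tetramethoxyphenyl formate F7. Methanolysis (cat. K2CO3, MeOH, N2) returns to phenol 4.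

Further compounds
F1 | step 4 | 4-isopropoxy-2,3,5,6-tetramethoxybenzaldehyde | CC(C)Oc1c(OC)c(OC)c(C=O)c(OC)c1OC
F2 | step 4 | lithium (4-methoxyphenyl)acetylide | [Li]C#Cc1ccc(OC)cc1
F3 | step 4 | rac-1-(4-isopropoxy-2,3,5,6-tetramethoxyphenyl)-3-(4-methoxyphenyl)prop-2-yn-1-ol | CC(C)Oc1c(OC)c(OC)c(C(O)C#Cc2ccc(OC)cc2)c(OC)c1OC
F4 | step 5 | 3-iodo-7-isopropoxy-5,6,8-trimethoxy-2-(4-methoxyphenyl)-4H-chromen-4-one | COc1ccc(-c2oc3c(OC)c(OC(C)C)c(OC)c(OC)c3c(=O)c2I)cc1
F5 | step 5 | 7-isopropoxy-5,6,8-trimethoxy-2-(4-methoxyphenyl)-4H-chromen-4-one | COc1ccc(-c2cc(=O)c3c(OC)c(OC)c(OC(C)C)c(OC)c3o2)cc1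
F6 | step 1 | 2,3,5,6-tetramethoxybenzaldehyde | O=Cc1c(OC)c(OC)cc(OC)c1OC
F7 | step 1 | 2,3,5,6-tetramethoxyphenyl formate | O=COc1c(OC)c(OC)cc(OC)c1OC
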